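The constants stand for no real mixture, and the outcome is calculated.

Divide one rate by another.

| setting | winter | midnight | summer |
|---|---|---|---|
| starting material | 20 mM | 20 mM | 20 mM |
| gas | 3.2 mM (held) | 3.2 mM (held) | 3.2 mM (held) |
| free enzyme | 4.0 µM | 4.0 µM | 4.0 µM |
| temperature | 20 °C | 40 °C | 0 °C |
| time | 10 d | 10 d | 10 d |

- which flask leads in amount of target, in percent of the starting material charged ("all alike" within 1.5 percentage points) (winter / midnight / summer / all alike)
- how much target is there at the end, in percent of the starting material charged: winter
- how much target is there at the end, in percent of the starting material charged: midnight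
- how much target is there at the end, in percent of the starting material charged: summer

- percent here means starting material units held: one self-condensation product counts as two
- for a step with 2 of a species take k times the square, and two of it per event
- at the start none of second substrate is dissolved
- constants are those at 40 °C; use the activation energies and enthalpies for any other temperature

    first complex ⇌ loaded enzyme + first product (K1 = 0.011 M, k1 = 0.51 s⁻¹, Ea1 = 66.0 kJ mol⁻¹, ΔH1 = −82.0 kJ mol⁻¹)
    second complex → free enzyme + target (k2 = 0.20 s⁻¹, Ea2 = 87.0 kJ mol⁻¹)
    2 starting material → self-condensation product (k3 = 2.6 × 10⁻⁴ L mol⁻¹ s⁻¹, Ea3 = 65.0 kJ mol⁻¹)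
    second substrate + loaded enzyme ⇌ second complex (K4 = 300 L mol⁻¹, k4 = 1200 L mol⁻¹ s⁻¹, Ea4 = 41.0 kJ mol⁻¹, ΔH4 = −90.0 kJ mol⁻¹)
    gas ⇌ second substrate, rate k5*(csat - [second substrate]) (k5 = 1.5 × 10⁻⁴ s⁻¹, csat = 3.2 mM)
    starting material + free enzyme ⇌ first complex (K6 = 84 L mol⁻¹, k6 = 26 L mol⁻¹ s⁻¹, Ea6 = 38.0 kJ mol⁻¹, ΔH6 = −28.0 kJ mol⁻¹)
    free enzyme → unfolded enzyme (k7 = 1.2 × 10⁻⁶ s⁻¹, Ea7 = 216 kJ mol⁻¹)
    (constants at 40 °C)

Each flask is a race for starting material. Enzyme takes it through a round: free enzyme binds it, first complex gives off first product, loaded enzyme takes second substrate, and second complex releases target. Meanwhile self-condensation takes starting material in pairs. Dissolved gas fills up with a mean time of 1.85 h, much shorter than the run, so I set [second substrate] at 3.2 mM. I add the mean times of the steps, counting the returns, into a round time at the charge. Enzyme charge over round time is the enzyme rate. The rows below give the round time, the ratio of rates at the charge, and the days the enzyme rate needs for the whole charge: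

- winter: 73.9 s, 1.43, 4.27 d
- midnight: 15.5 s, 1.24, 0.898 d
- summer: 780 s, 0.954, 45.2 d

Call the middle column the split, the enzyme rate over the rate at which self-condensation removes starting material, both at the charge. It is a selectivity factor: time has dropped out, and it tells what each unit of starting material does next.

Read the last column first. By this reckoning winter and midnight finish inside 10 d, so I take their target from their split. Summer does not, so I reckon its target as the enzyme rate times the time, 22.1%.

Now read the middle column. Winter stands highest, but check the midnight row first. Its enzyme rate, 22.3 mM d⁻¹, is a large part of what the gas can deliver, 41.5 mM d⁻¹, so I reckon [second substrate] to sag. The terms without second substrate take 10.1 s. Setting transfer equal to enzyme rate gives 17.7 mM d⁻¹ at [second substrate] 1.84 mM, and the midnight split drops to 0.982, below winter.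

As [starting material] falls, self-condensation falls with its square. With the enzyme rate held at its value at the charge, the share going to enzyme at a fraction of the charge is the split over the split plus that fraction squared. Averaging this share over the charge by Simpson's rule gives 83.2% for winter and 78.1% for midnight. I commit to these and to the summer figure.

The forecast puts winter first, with 82%, 73% and 22% for winter, midnight and summer, and says of summer “the run is incomplete”.

The simulation puts winter first, with 82.0% for winter, 71.6% for midnight and 21.9% for summer.

Midnight stands 6.5 percentage points below my figure and below winter, whose split of 1.43 was the higher. Of what midnight's target lacks of the full charge, self-condensation is the main reason: struck out, midnight reaches >99.9%. In summer at 10.0 d, 83.8% of the enzyme stands as second complex, the resting state. The neighbour of summer with 0.0024 mM of free enzyme has a split of 0.572, reckons to 13.3% and stands at 13.2%.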